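**Assumption (remark on the chemistry):** the target has no stereocentre and no stereogenic double bond, so "single enantiomer" is taken to mean the single constitution drawn. The only stereochemical issue in the route is the Z geometry of intermediate 6.

## Retrosynthetic overview

1. Ring A of the target is a 4-methoxyphenol: C8–OH is para to C5–OMe, and the lactone oxygen O1 sits on C8a, ortho to that free OH. The O1–C8a bond is therefore cut as a phenol-triggered dehydrogenative C–H lactonisation of the open (Z)-3,3-diarylacrylic acid 6, which closes the pyranone ring without any protecting group.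
2. Acid 6 is cut at C4–C4a: trans-hydroarylation of arylpropiolic acid 4 by commercial 2,4-dimethoxyphenol 5 through its C5 (para to the 2-OMe), which also sets the Z geometry.
3. Acid 4 comes from carboxylation of commercial 4-ethynyl-1,2-dimethoxybenzene 1.
4. Ring order: ring A and the veratryl ring are bought; the pyranone ring (O1–C2–C3–C4–C4a–C8a) is the only ring formed, and it is formed last.

Key step: step 3

## Route

**Step 1**
Reactants: 1 4-ethynyl-1,2-dimethoxybenzene
Product: 4 3-(3,4-dimethoxyphenyl)prop-2-ynoic acid, via lithium acetylide 2 (not isolated), via lithium propiolate 3 (not isolated)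
Conditions: n-BuLi (1.05 equiv), THF, −78 °C; CO2 (dry, excess), −78 °C → rt; aq. HCl
Reagents that add atoms: carbon dioxide, O=C=O
Why: Deprotonation of the terminal alkyne by n-BuLi and carboxylation of the lithium acetylide with CO2 is the standard route to arylpropiolic acids, and the aryl methyl ethers are inert at −78 °C.

**Step 2**
Reactants: 4 3-(3,4-dimethoxyphenyl)prop-2-ynoic acid; 5 2,4-dimethoxyphenol (1.5 equiv)
Product: 6 (2Z)-3-(3,4-dimethoxyphenyl)-3-(5-hydroxy-2,4-dimethoxyphenyl)prop-2-enoic acid
Conditions: Pd(OAc)2 (5 mol %), dry TFA/CH2Cl2 (4:1), 0 °C → rt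
Reagents that add atoms: none
Why: In this Fujiwara-type Pd(II)/TFA trans-hydroarylation of an alkynoic acid, the most nucleophilic ring carbon of 5, C5 (para to the 2-OMe, ortho to the 4-OMe, meta to the OH), should attack the Pd(II)-activated alkyne at the veratryl-bearing β-carbon anti to the metal, so that protodepalladation leaves the new aryl cis to CO2H (Z), an arrangement also expected to be the thermodynamic one because the ortho-substituted, twisted aryl lies next to CO2H, and the phenol, being meta to the new bond, cannot lactonise.

**Step 3**
Reactants: 6 (2Z)-3-(3,4-dimethoxyphenyl)-3-(5-hydroxy-2,4-dimethoxyphenyl)prop-2-enoic acid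
Product: 8 8-hydroxy-5,7,3',4'-tetramethoxy-4-phenylcoumarin [4-(3,4-dimethoxyphenyl)-8-hydroxy-5,7-dimethoxy-2H-chromen-2-one], via dienone lactone 7 (not isolated)
Conditions: PhI(OAc)2 (1.05 equiv, slow addition), (CF3)2CHOH/CH2Cl2 (1:1), 4 Å MS, −20 → 0 °C; aq. Na2S2O3
Reagents that add atoms: none
Why: Proposed new method: two-electron oxidation of the C8 phenol of 6 by iodine(III) (ligand exchange at oxygen, loss of PhI) should give the phenoxonium ion of the 4-methoxyphenol unit of ring A, stabilised by the para C5–OMe and the ortho C7–OMe, and the carboxyl group held by the Z alkene at C4a captures it at the only unsubstituted ortho carbon, C8a, to give dienone 7, whose C8a–H enolises to restore the arene as the catechol monoester 8. The closest known reaction types are the PhI(OAc)2-mediated dearomatising spirolactonisation of phenols that carry a carboxylic acid tether, the Wessely-type ortho-acyloxylation of phenols, and the hypervalent-iodine oxidative cyclisation of 3,3-diarylacrylic acids to 4-arylcoumarins; not yet shown is capture of a phenoxonium ion at an ortho C–H carbon by an acrylic acid with rearomatisation. The pyranone ring (O1–C2–C3–C4–C4a–C8a) closes by O1–C8a bond formation in a six-membered mode, formally 6-endo-trig with respect to the C4a=C8a bond of the cation, and is geometrically possible only because CO2H and ring A are cis. No stereocentre results, since the transient sp3 C8a of 7 is lost on tautomerisation. The step needs ortho (C8a) over para (C5) capture: the para adduct is a mixed acyl methyl ketal that cannot aromatise and should revert by ionisation in HFIP, whereas the ortho adduct aromatises irreversibly, and the strained five-membered C–C closure by the veratryl ring should not compete. Chemoselectivity for ring A over the veratryl ring and the alkene rests on the fast ligand exchange of the phenol at iodine(III) at low temperature, over-oxidation is limited because the acyloxy-substituted phenol of 8 is less electron-rich than that of 6, and sieves exclude the water that would lead to a p-quinone.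

## Compound list

Compounds 2, 3 and 7 form in the flask and are not isolated; 7 is racemic at its transient C8a.

1 | 4-ethynyl-1,2-dimethoxybenzene | C#Cc1ccc(OC)c(OC)c1 | starting material
2 | lithium (3,4-dimethoxyphenyl)acetylide | [Li+].[C-]#Cc1ccc(OC)c(OC)c1 | intermediate
3 | lithium 3-(3,4-dimethoxyphenyl)prop-2-ynoate | [Li+].[O-]C(=O)C#Cc1ccc(OC)c(OC)c1 | intermediate
4 | 3-(3,4-dimethoxyphenyl)prop-2-ynoic acid | OC(=O)C#Cc1ccc(OC)c(OC)c1 | intermediate
5 | 2,4-dimethoxyphenol | COc1ccc(O)c(OC)c1 | starting material
6 | (2Z)-3-(3,4-dimethoxyphenyl)-3-(5-hydroxy-2,4-dimethoxyphenyl)prop-2-enoic acid | OC(=O)/C=C(\c1cc(O)c(OC)cc1OC)c1ccc(OC)c(OC)c1 | intermediate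
7 | 4-(3,4-dimethoxyphenyl)-5,7-dimethoxy-8aH-chromene-2,8-dione | COc1ccc(cc1OC)C1=CC(=O)OC2C(=O)C(OC)=CC(OC)=C12 | intermediate
8 | 8-hydroxy-5,7,3',4'-tetramethoxy-4-phenylcoumarin | COc1ccc(-c2cc(=O)oc3c(O)c(OC)cc(OC)c23)cc1OC | target

## Step count and risk

Total step count: 3
Longest linear sequence: 3 steps (1 → 4 → 6 → 8)

**Steps most likely to fail, riskiest first**

Step 3 (proposed new method). What may go wrong: capture of the phenoxonium ion by water or acetate instead of the internal carboxyl group, para capture that does not revert, or further oxidation of the product phenol, all of which lead to quinone formation instead of ortho lactonisation. The fallback uses known chemistry and gives up the C–H oxidation; it sets out from acid 4 and comes back to the route at 8. Purchased 2-hydroxy-4,6-dimethoxybenzaldehyde F1 should undergo Dakin oxidation (H2O2, H3BO3, cat. H2SO4, THF, rt; then mild hydrolysis of the formate) to 3,5-dimethoxybenzene-1,2-diol F2, which already holds the C8 and C8a oxygens. F2 and 4 would then be joined under Pd(OAc)2 (cat.), TFA/CH2Cl2, rt, the known coumarin synthesis from a phenol and an arylpropiolic acid. Hydroarylation at the ring carbon of F2 that lies between OH and OMe (its C6), followed by spontaneous lactonisation onto the adjacent OH, should give 8. The adduct formed at C4 of F2 has no neighbouring OH, cannot lactonise, and would be removed as an acid with aqueous NaHCO3.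

Step 2. What may go wrong: attack of the phenol through C6 or C3 instead of C5, erosion of the alkene geometry in TFA, and oligomerisation of the alkynoic acid. The fallback replaces the hydroarylation by acylation and carbonyl olefination; it sets out from 5 and comes back at 6. Phenol 5 would be acylated (PivCl, Et3N, DMAP, CH2Cl2) to 2,4-dimethoxyphenyl 2,2-dimethylpropanoate F3. Friedel–Crafts acylation of F3 with 3,4-dimethoxybenzoyl chloride (SnCl4, CH2Cl2, 0 °C) should occur para to the 2-OMe and give 5-(3,4-dimethoxybenzoyl)-2,4-dimethoxyphenyl 2,2-dimethylpropanoate F4. Peterson olefination of F4 (ethyl (trimethylsilyl)acetate, LDA, THF, −78 °C → rt) should give ethyl 3-(3,4-dimethoxyphenyl)-3-[2,4-dimethoxy-5-(pivaloyloxy)phenyl]prop-2-enoate F5 as an E/Z mixture. LiOH (THF/MeOH/H2O, 50 °C) would cleave both esters to 6 together with (2E)-3-(3,4-dimethoxyphenyl)-3-(5-hydroxy-2,4-dimethoxyphenyl)prop-2-enoic acid F6. The mixture would be equilibrated (cat. I2, visible light) towards the Z isomer, which is expected to be favoured, and 6 crystallised.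

Step 1. What may go wrong: quenching of the acetylide by adventitious proton sources before carboxylation, and loss of CO2 from the electron-rich arylpropiolic acid during acidic work-up or concentration. The fallback replaces the organolithium carboxylation by a Pd-catalysed carbonylation; it sets out from 1 and comes back at 4. Oxidative methoxycarbonylation of 1 (PdCl2 cat., CuCl2, NaOAc, CO 1 atm, MeOH, rt) should give methyl 3-(3,4-dimethoxyphenyl)prop-2-ynoate F7, and cold saponification (LiOH, THF/H2O, 0 °C; then careful acidification) should give 4.

## Further compounds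

F1 | step 3 | 2-hydroxy-4,6-dimethoxybenzaldehyde | COc1cc(OC)c(C=O)c(O)c1
F2 | step 3 | 3,5-dimethoxybenzene-1,2-diol | COc1cc(O)c(O)c(OC)c1
F3 | step 2 | 2,4-dimethoxyphenyl 2,2-dimethylpropanoate | CC(C)(C)C(=O)Oc1ccc(OC)cc1OC
F4 | step 2 | 5-(3,4-dimethoxybenzoyl)-2,4-dimethoxyphenyl 2,2-dimethylpropanoate | CC(C)(C)C(=O)Oc1cc(C(=O)c2ccc(OC)c(OC)c2)c(OC)cc1OC
F5 | step 2 | ethyl 3-(3,4-dimethoxyphenyl)-3-[2,4-dimethoxy-5-(pivaloyloxy)phenyl]prop-2-enoate (E/Z mixture) | CCOC(=O)C=C(c1ccc(OC)c(OC)c1)c1cc(OC(=O)C(C)(C)C)c(OC)cc1OC
F6 | step 2 | (2E)-3-(3,4-dimethoxyphenyl)-3-(5-hydroxy-2,4-dimethoxyphenyl)prop-2-enoic acid | OC(=O)/C=C(/c1cc(O)c(OC)cc1OC)c1ccc(OC)c(OC)c1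
F7 | step 1 | methyl 3-(3,4-dimethoxyphenyl)prop-2-ynoate | COC(=O)C#Cc1ccc(OC)c(OC)c1
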